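**Retrosynthetic overview**
- The target comes from the 3β-hydroxy diacid by late O-acetylation, and that from a bicyclic 3β,19-diol ester (C19 CH2OH → CO2H, ester hydrolysis).
- Both rings and the C3–O bond trace back to an acyclic (Z)-allylic alcohol tetraene. The key step is a hydroxyl-directed asymmetric epoxidation that makes the C3–O bond and sets the only externally controlled stereocentre. The epoxide is opened in the same flask: ring A closes first (C4–C5), then ring B (C9–C10), and an allylsilane terminator delivers the 8(17)-methylene.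
- The tetraene comes from a methyl ketone (olefination), itself assembled from a terminal enynol, a Me3SiCH2 unit and methyl vinyl ketone (carbocupration/conjugate addition fixes the allylsilane geometry).
- The enynol comes from geranyl chloride by ozonolytic trimming, (Z)-selective olefination/reduction (future C19) and propargylation.

Assumption: catalogue reagents (geranyl chloride, the Still–Gennari propionate phosphonate, 1-(trimethylsilyl)propyne, Me3SiCH2MgCl solution, methyl vinyl ketone, trimethyl phosphonoacetate) are taken as cheap commercial starting materials.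

Step 1
Reactants: 1 geranyl chloride [(2E)-1-chloro-3,7-dimethylocta-2,6-diene]
Product: 3 (4E)-6-chloro-4-methylhex-4-enal, via ozonide 2 (not isolated)
Conditions: O3 (1.0 equiv, Sudan Red 7B end point), CH2Cl2, −78 °C; then PPh3, −78 °C → rt
Reagents that add atoms: ozone, [O-][O+]=O
Why: Chemoselective ozonolysis, because the electron-rich isopropylidene alkene reacts much faster than the alkene deactivated by the allylic chloride and the dye end point stops the reaction after one equivalent; no stereocentre is formed and the (E)-alkene is untouched.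

Step 2
Reactants: 3 (4E)-6-chloro-4-methylhex-4-enal; 4 ethyl 2-[bis(2,2,2-trifluoroethoxy)phosphoryl]propanoate
Product: 5 ethyl (2Z,6E)-8-chloro-2,6-dimethylocta-2,6-dienoate
Conditions: KN(SiMe3)2, 18-crown-6, THF, −78 °C
Reagents that add atoms: none
Why: Still–Gennari olefination, in which the electron-poor bis(trifluoroethyl) phosphonate eliminates under kinetic control to the (Z)-trisubstituted enoate, placing the future C19 carbon cis to the chain.

Step 3
Reactants: 5 ethyl (2Z,6E)-8-chloro-2,6-dimethylocta-2,6-dienoate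
Product: 6 (2Z,6E)-8-chloro-2,6-dimethylocta-2,6-dien-1-ol
Conditions: i-Bu2AlH (2.2 equiv), CH2Cl2, −78 °C
Reagents that add atoms: none
Why: 1,2-Reduction of the enoate by the aluminium hydride gives the allylic alcohol without touching the alkene geometry or the allylic chloride at −78 °C.

Step 4
Reactants: 6 (2Z,6E)-8-chloro-2,6-dimethylocta-2,6-dien-1-ol; 7 1-(trimethylsilyl)propyne
Product: 9 (2Z,6E)-2,6-dimethylundeca-2,6-dien-10-yn-1-ol, via silylalkyne 8 (not isolated)
Conditions: 7 (2.2 equiv), n-BuLi (2.2 equiv), THF, −78 → −20 °C; then 6, −78 → 0 °C; then MeOH, K2CO3, rt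
Reagents that add atoms: none
Why: SN2 alkylation of the primary allylic chloride by the propargylic carbon of lithiated silylpropyne (the first equivalent only deprotonates the hydroxyl), followed by base-mediated protodesilylation of the alkynyl C–Si bond, leaves both alkene geometries intact.

Step 5
Reactants: 9 (2Z,6E)-2,6-dimethylundeca-2,6-dien-10-yn-1-ol; 10 (trimethylsilyl)methylmagnesium chloride (Me3SiCH2MgCl); 11 methyl vinyl ketone (but-3-en-2-one)
Product: 14 (5Z,9E,13Z)-15-hydroxy-10,14-dimethyl-6-[(trimethylsilyl)methyl]pentadeca-5,9,13-trien-2-one, via alkenylcopper 12 (not isolated), via bis-silyl enol ether 13 (not isolated)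
Conditions: 10 (3.2 equiv), CuBr·SMe2 (2.1 equiv), Et2O/Me2S, −40 °C; then 9, −25 → −10 °C; then 11, Me3SiCl, THF, −78 → −30 °C; then NH4Cl/NH3 (aq); K2CO3, MeOH, 0 °C
Reagents that add atoms: none
Why: Normant syn-carbocupration puts Me3SiCH2 on the internal alkyne carbon and copper on the terminus, and the Me3SiCl-accelerated conjugate addition to the enone proceeds with retention, so the CH2SiMe3 group and the new side chain are cis, the alkene geometry that later gives the 9β side chain.

Step 6
Reactants: 14 (5Z,9E,13Z)-15-hydroxy-10,14-dimethyl-6-[(trimethylsilyl)methyl]pentadeca-5,9,13-trien-2-one; 15 trimethyl phosphonoacetate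
Product: 16 methyl (2E,6Z,10E,14Z)-16-hydroxy-3,11,15-trimethyl-7-[(trimethylsilyl)methyl]hexadeca-2,6,10,14-tetraenoate
Conditions: 15 (1.5 equiv), NaH (1.5 equiv), THF, 0 → 45 °C; (2Z)-isomer removed on AgNO3-impregnated silica
Reagents that add atoms: none
Why: Horner–Wadsworth–Emmons olefination of the methyl ketone gives mainly the (2E)-enoate (about 4:1 expected), and the stabilised phosphonate anion is too weak a base to deprotonate the free alcohol.

Step 7
Reactants: 16 methyl (2E,6Z,10E,14Z)-16-hydroxy-3,11,15-trimethyl-7-[(trimethylsilyl)methyl]hexadeca-2,6,10,14-tetraenoate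
Product: 18 methyl (13E)-3β,19-dihydroxylabda-8(17),13-dien-15-oate, via epoxy alcohol 17 (not isolated)
Conditions: Ti(OiPr)4 (10 mol%), D-(−)-diethyl tartrate (12 mol%), t-BuOOH (1.1 equiv), 4 Å molecular sieves, CH2Cl2, −20 °C; then (CF3)2CHOH (equal volume), −20 → 10 °C
Reagents that add atoms: tert-butyl hydroperoxide, CC(C)(C)OO
Why: Proposed new method: a one-flask epoxidation–bicyclisation cascade in which hydroxyl-directed Ti–tartrate oxygen transfer (Sharpless asymmetric epoxidation, D-tartrate face) forms the C3–O bond as the (2R,3S)-epoxide 17, and the added fluoroalcohol then ionises the tertiary C4–O bond of the titanium- and hydrogen-bond-activated epoxide, so that C5=C10 attacks C4 with inversion (the hydroxymethyl cis to the chain becomes the axial C19), the chair–chair array adds anti across both alkenes (ring A then ring B; 5α-H, 10β-CH3, 9β side chain) and loss of Me3Si from the β-silyl cation fixes the 8(17)-alkene; the closest known reactions are the Sharpless epoxidation with in-flask use of the epoxy alcohol and Lewis-acid- or fluoroalcohol-promoted epoxide-initiated polyene cyclisation terminated by an allylsilane, not yet run as one catalytic cascade on a free 2,3-epoxy alcohol.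

Step 8
Reactants: 18 methyl (13E)-3β,19-dihydroxylabda-8(17),13-dien-15-oate
Product: 20 (13E)-3β-hydroxy-15-methoxy-15-oxolabda-8(17),13-dien-19-oic acid, via aldehyde 19 (not isolated)
Conditions: TEMPO (10 mol%), PhI(OAc)2 (1.2 equiv), CH2Cl2, rt; then t-BuOH/H2O, 2-methylbut-2-ene, NaH2PO4, NaClO2, 0 °C → rt
Reagents that add atoms: sodium chlorite, [Na+].[O-]Cl=O
Why: Oxoammonium (nitroxyl-catalysed) oxidation is selective for the primary C19 alcohol over the secondary 3β-alcohol, and Pinnick oxidation with an alkene scavenger then converts the aldehyde to the acid without touching the alkenes or any stereocentre.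

Step 9
Reactants: 20 (13E)-3β-hydroxy-15-methoxy-15-oxolabda-8(17),13-dien-19-oic acid
Product: 21 (13E)-3β-hydroxylabda-8(17),13-diene-15,19-dioic acid
Conditions: LiOH (5 equiv), THF/MeOH/H2O, 45 °C; then aq. HCl to pH 3, 0 °C
Reagents that add atoms: lithium hydroxide, [Li+].[OH-]
Why: Saponification of the unhindered C15 methyl ester proceeds by acyl–oxygen cleavage, while the C19 carboxylate cannot undergo retro-aldol cleavage, so the β-hydroxy acid and all stereocentres survive.

Step 10
Reactants: 21 (13E)-3β-hydroxylabda-8(17),13-diene-15,19-dioic acid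
Product: 23 3β-acetoxy-agathic acid [(13E)-3β-acetoxylabda-8(17),13-diene-15,19-dioic acid], via mixed anhydride 22 (not isolated)
Conditions: Ac2O, pyridine, DMAP (10 mol%), rt; then H2O, rt
Reagents that add atoms: acetic anhydride, CC(=O)OC(C)=O
Why: DMAP-catalysed O-acylation of the equatorial 3β-hydroxyl leaves the C3–O bond and its configuration untouched, and the transient carboxylic–acetic mixed anhydrides hydrolyse at the acetyl carbonyl on adding water to return both acids.

**Compound list**
1 | geranyl chloride, (2E)-1-chloro-3,7-dimethylocta-2,6-diene | CC(C)=CCC/C(C)=C/CCl | starting material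
2 | 3-[(3E)-5-chloro-3-methylpent-3-en-1-yl]-5,5-dimethyl-1,2,4-trioxolane (ozonide, racemic at the ring CH) | CC1(C)OOC(CC/C(C)=C/CCl)O1 | intermediate
3 | (4E)-6-chloro-4-methylhex-4-enal | O=CCC/C(C)=C/CCl | intermediate
4 | ethyl 2-[bis(2,2,2-trifluoroethoxy)phosphoryl]propanoate | CCOC(=O)C(C)P(=O)(OCC(F)(F)F)OCC(F)(F)F | starting material
5 | ethyl (2Z,6E)-8-chloro-2,6-dimethylocta-2,6-dienoate | CCOC(=O)/C(C)=C\CC/C(C)=C/CCl | intermediate
6 | (2Z,6E)-8-chloro-2,6-dimethylocta-2,6-dien-1-ol | OC/C(C)=C\CC/C(C)=C/CCl | intermediate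
7 | 1-(trimethylsilyl)propyne | CC#C[Si](C)(C)C | starting material
8 | (2Z,6E)-2,6-dimethyl-11-(trimethylsilyl)undeca-2,6-dien-10-yn-1-ol (present as its lithium alkoxide) | OC/C(C)=C\CC/C(C)=C/CCC#C[Si](C)(C)C | intermediate
9 | (2Z,6E)-2,6-dimethylundeca-2,6-dien-10-yn-1-ol | OC/C(C)=C\CC/C(C)=C/CCC#C | intermediate
10 | (trimethylsilyl)methylmagnesium chloride, Me3SiCH2MgCl | C[Si](C)(C)C[Mg]Cl | starting material
11 | methyl vinyl ketone, but-3-en-2-one | CC(=O)C=C | starting material
12 | chloromagnesium (2Z,6E,10Z)-11-cuprio-2,6-dimethyl-10-[(trimethylsilyl)methyl]undeca-2,6,10-trien-1-olate (Cu cis to CH2SiMe3) | Cl[Mg]OC/C(C)=C\CC/C(C)=C/CC/C(C[Si](C)(C)C)=C/[Cu] | intermediate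
13 | (2Z,5Z,9E,13Z)-10,14-dimethyl-6-[(trimethylsilyl)methyl]-2,15-bis(trimethylsilyloxy)pentadeca-2,5,9,13-tetraene | C[Si](C)(C)OC/C(C)=C\CC/C(C)=C/CC/C(C[Si](C)(C)C)=C/C/C=C(/C)O[Si](C)(C)C | intermediate
14 | (5Z,9E,13Z)-15-hydroxy-10,14-dimethyl-6-[(trimethylsilyl)methyl]pentadeca-5,9,13-trien-2-one | OC/C(C)=C\CC/C(C)=C/CC/C(C[Si](C)(C)C)=C/CCC(C)=O | intermediate
15 | trimethyl phosphonoacetate | COC(=O)CP(=O)(OC)OC | starting material
16 | methyl (2E,6Z,10E,14Z)-16-hydroxy-3,11,15-trimethyl-7-[(trimethylsilyl)methyl]hexadeca-2,6,10,14-tetraenoate | OC/C(C)=C\CC/C(C)=C/CC/C(C[Si](C)(C)C)=C/CC/C(C)=C/C(=O)OC | intermediate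
17 | methyl (2E,6Z,10E)-13-[(2S,3R)-3-(hydroxymethyl)-3-methyloxiran-2-yl]-3,11-dimethyl-7-[(trimethylsilyl)methyl]trideca-2,6,10-trienoate | OC[C@@]1(C)O[C@H]1CC/C(C)=C/CC/C(C[Si](C)(C)C)=C/CC/C(C)=C/C(=O)OC | intermediate
18 | methyl (13E)-3β,19-dihydroxylabda-8(17),13-dien-15-oate (normal labdane: 5α-H, 9α-H, 10β-CH3, 19 = axial 4β-CH2OH) | C=C1CC[C@@H]2[C@](C)(CC[C@H](O)[C@]2(C)CO)[C@H]1CC/C(C)=C/C(=O)OC | intermediate
19 | methyl (13E)-3β-hydroxy-19-oxolabda-8(17),13-dien-15-oate | C=C1CC[C@@H]2[C@](C)(CC[C@H](O)[C@]2(C)C=O)[C@H]1CC/C(C)=C/C(=O)OC | intermediate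
20 | (13E)-3β-hydroxy-15-methoxy-15-oxolabda-8(17),13-dien-19-oic acid | C=C1CC[C@@H]2[C@](C)(CC[C@H](O)[C@]2(C)C(=O)O)[C@H]1CC/C(C)=C/C(=O)OC | intermediate
21 | (13E)-3β-hydroxylabda-8(17),13-diene-15,19-dioic acid (3β-hydroxyagathic acid) | C=C1CC[C@@H]2[C@](C)(CC[C@H](O)[C@]2(C)C(=O)O)[C@H]1CC/C(C)=C/C(=O)O | intermediate
22 | (13E)-3β-acetoxylabda-8(17),13-diene-15,19-dioic bis(acetic) anhydride | C=C1CC[C@@H]2[C@](C)(CC[C@H](OC(C)=O)[C@]2(C)C(=O)OC(C)=O)[C@H]1CC/C(C)=C/C(=O)OC(C)=O | intermediate
23 | 3β-acetoxy-agathic acid, (3S,4R,5R,9S,10R,13E)-3-acetoxylabda-8(17),13-diene-15,19-dioic acid | C=C1CC[C@@H]2[C@](C)(CC[C@H](OC(C)=O)[C@]2(C)C(=O)O)[C@H]1CC/C(C)=C/C(=O)O | target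

**Step count and risks**

Total step count: 10. Longest linear sequence: 10 steps (1 → 23, fully linear). The enantiomeric excess set in step 7 (at least 90% expected) can be raised by recrystallising diacid 21 or the target 23.

The three steps most likely to fail are steps 5, 6 and 7.

Step 5 (silylmethyl carbocupration and conjugate addition). The silylmethylcopper reagent transfers its group reluctantly, and the alkenylcopper may add poorly to the enone. The fallback sets out from 9 and comes back to the route at 14. The approach changes from a stoichiometric organocopper to a nickel-catalysed three-component coupling. Alkyne 9, enone 11 and bis[(trimethylsilyl)methyl]zinc F1 (made from 10 and ZnCl2; the excess also deprotonates the hydroxyl) are combined with Ni(cod)2/PPh3 and Me3SiCl in THF. Zerovalent nickel couples enone and alkyne oxidatively to a nickelacycle, the zinc reagent delivers CH2SiMe3 to the internal alkyne carbon, and reductive elimination gives the same syn-addition product, the bis-silyl enol ether 13. Methanolysis (K2CO3, MeOH) gives 14.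

Step 6 (E/Z ratio of the olefination). If the (2Z)-isomer cannot be removed cleanly, the fallback sets out from 14 and comes back at 16. The methyl ketone is converted through its kinetic enol phosphate (LiN(i-Pr)2, ClP(O)(OEt)2, THF, −78 °C; then more LiN(i-Pr)2, −78 °C → rt) into the terminal alkyne (2Z,6E,10Z)-2,6-dimethyl-10-[(trimethylsilyl)methyl]pentadeca-2,6,10-trien-14-yn-1-ol F2. Zirconium-catalysed methylalumination (AlMe3, Cp2ZrCl2, CH2Cl2; syn addition, methyl to the internal carbon) and trapping of the alkenylalane with ClCO2Me then give 16 as the (2E)-isomer only.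

Step 7 (proposed new cascade). Possible failures are capture of the C10 cation by the free C19 hydroxyl (a 19,10-ether), opening of the epoxide at C3, or protodesilylation before cyclisation. The fallback uses known chemistry only, sets out from 16 and comes back at 18. The Sharpless epoxidation is run alone (same catalyst, aqueous work-up) and epoxy alcohol 17 is isolated. Silylation (t-BuMe2SiCl, imidazole, DMF) gives the 19-O-tert-butyldimethylsilyl ether of epoxy alcohol 17 F3. A stoichiometric Lewis acid (MeAlCl2, CH2Cl2, −78 °C) then effects the epoxide-initiated cation–olefin bicyclisation with allylsilane termination to give methyl (13E)-19-[tert-butyl(dimethyl)silyl]oxy-3β-hydroxylabda-8(17),13-dien-15-oate F4. Desilylation with Bu4NF in THF gives 18.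

Further compounds
F1 | step 5 | bis[(trimethylsilyl)methyl]zinc | C[Si](C)(C)C[Zn]C[Si](C)(C)C
F2 | step 6 | (2Z,6E,10Z)-2,6-dimethyl-10-[(trimethylsilyl)methyl]pentadeca-2,6,10-trien-14-yn-1-ol | OC/C(C)=C\CC/C(C)=C/CC/C(C[Si](C)(C)C)=C/CCC#C
F3 | step 7 | 19-O-tert-butyldimethylsilyl ether of epoxy alcohol 17, methyl (2E,6Z,10E)-13-[(2S,3R)-3-{[tert-butyl(dimethyl)silyl]oxymethyl}-3-methyloxiran-2-yl]-3,11-dimethyl-7-[(trimethylsilyl)methyl]trideca-2,6,10-trienoate | CC(C)(C)[Si](C)(C)OC[C@@]1(C)O[C@H]1CC/C(C)=C/CC/C(C[Si](C)(C)C)=C/CC/C(C)=C/C(=O)OC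
F4 | step 7 | methyl (13E)-19-[tert-butyl(dimethyl)silyl]oxy-3β-hydroxylabda-8(17),13-dien-15-oate | C=C1CC[C@@H]2[C@](C)(CC[C@H](O)[C@]2(C)CO[Si](C)(C)C(C)(C)C)[C@H]1CC/C(C)=C/C(=O)OC
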